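**Retrosynthetic overview**
- The target is released by desilylation of a bis-silyl diketone. The diketone comes from Dess–Martin oxidation of a hydroxy ketone made by joining ring/epoxide lactol 17 and aryl–alkene carbonate 28 at the acyl–CH2 bond (palladium/carbene umpolung allylation, the new step).
- Carbonate 28: zirconium-catalysed carboalumination of propargyl alcohol and palladium-catalysed alkenyl–benzyl coupling with benzyl chloride 24, which fixes the E-alkene. 24 comes from o-cresol by ortho-formylation, Elbs oxidation, silylation, reduction and chlorination.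
- Lactol 17: allylation/lactonisation of aldehyde acid 10, cross-metathesis to the prenyl group, Shi epoxidation, half-reduction.
- Aldehyde acid 10: ozonolysis of an enantioenriched silyl enol ether from chiral-base desymmetrisation of meso cis-1,5-dimethylbicyclo[3.3.0]octan-3-one 6, made from 1,2-dimethylcyclopentene by dichloroketene [2+2], CH2N2 ring expansion and dechlorination.
- Ring order: cyclopentane (bought) → cyclobutanone → second cyclopentanone (later cleaved) → temporary δ-lactone/lactol → oxirane; the arene is bought.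

Assumptions: 1,2-dimethylcyclopentene is purchased; one enantiomer of the amide base is assumed, by analogy with related cis-bicyclo[3.3.0]octan-3-ones, to give enol ether 8; the carbinol and lactol carbons of 12, 13, 15, 16, 17 and 29 are epimer mixtures that are erased in step 18.

**Route**

Step 1
Reactants: 1 1,2-dimethylcyclopentene; 2 trichloroacetyl chloride
Product: 4 cis-7,7-dichloro-1,5-dimethylbicyclo[3.2.0]heptan-6-one (racemate), via dichloroketene 3 (not isolated)
Conditions: Zn (activated dust), Et2O/DME, ultrasound, 15–20 °C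
Reagents that add atoms: none
Why: Ketene–alkene [2+2] cycloaddition; dichloroketene adds suprafacially across the tetrasubstituted alkene, so both quaternary carbons form at once with the two methyls cis.

Step 2
Reactants: 4 cis-7,7-dichloro-1,5-dimethylbicyclo[3.2.0]heptan-6-one
Product: 5 cis-2,2-dichloro-1,5-dimethylbicyclo[3.3.0]octan-3-one (racemate)
Conditions: CH2N2 (3 equiv), Et2O, MeOH (cat.), 0 °C → rt
Reagents that add atoms: diazomethane, C=[N+]=[N-]
Why: Diazomethane ring expansion (second stage of the Greene cyclopentannulation); the non-chlorinated ring-fusion carbon migrates, so CH2 enters between it and the carbonyl, and the stereocentres are untouched.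

Step 3
Reactants: 5 cis-2,2-dichloro-1,5-dimethylbicyclo[3.3.0]octan-3-one
Product: 6 cis-1,5-dimethylbicyclo[3.3.0]octan-3-one (meso)
Conditions: Zn, AcOH, 70 °C
Reagents that add atoms: none
Why: Reductive dechlorination through the zinc enolate gives the mirror-symmetric ketone, so the racemic nature of 4 and 5 no longer matters.

Step 4
Reactants: 6 cis-1,5-dimethylbicyclo[3.3.0]octan-3-one
Product: 8 trimethyl{[(3aS,6aR)-3a,6a-dimethyl-1,3a,4,5,6,6a-hexahydropentalen-2-yl]oxy}silane, via lithium enolate 7 (not isolated)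
Conditions: C2-symmetric bis(1-phenylethyl)amine (used as whichever enantiomer delivers 8), n-BuLi, LiCl, THF, −78 °C; then 6 + Me3SiCl (internal quench), −100 °C
Reagents that add atoms: chlorotrimethylsilane, C[Si](C)(C)Cl
Why: Enantioselective deprotonation with a chiral lithium amide (Simpkins-type desymmetrisation) removes one of the enantiotopic α-CH2 protons, which fixes the absolute configuration of both quaternary carbons.

Step 5
Reactants: 8 trimethyl{[(3aS,6aR)-3a,6a-dimethyl-1,3a,4,5,6,6a-hexahydropentalen-2-yl]oxy}silane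
Product: 10 2-[(1R,2R)-2-formyl-1,2-dimethylcyclopentyl]acetic acid, via trimethylsilyl ester 9 (not isolated)
Conditions: O3, CH2Cl2, −78 °C; Me2S, −78 °C → rt; aqueous work-up (pH 3)
Reagents that add atoms: ozone, [O-][O+]=O
Why: Ozonolysis of the silyl enol ether gives the aldehyde on one ring carbon and, after hydrolysis of the silyl ester, the acetic acid arm on the other; neither quaternary centre can epimerise.

Step 6
Reactants: 10 2-[(1R,2R)-2-formyl-1,2-dimethylcyclopentyl]acetic acid; 11 allylmagnesium bromide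
Product: 13 (4aR,7aR)-4a,7a-dimethyl-1-(prop-2-en-1-yl)hexahydrocyclopenta[c]pyran-3(1H)-one (C-1 epimers), via hydroxy acid 12 (not isolated)
Conditions: CH2=CHCH2MgBr (2.5 equiv), THF, −78 → 0 °C; 1 M HCl; TsOH (cat.), CH2Cl2, rt
Reagents that add atoms: none
Why: Grignard 1,2-addition to the aldehyde (the magnesium carboxylate is inert) followed by acid-catalysed lactonisation; the new carbinol centre is formed unselectively and is oxidised away in step 18.

Step 7
Reactants: 13 (4aR,7aR)-4a,7a-dimethyl-1-(prop-2-en-1-yl)hexahydrocyclopenta[c]pyran-3(1H)-one; 14 2-methyl-2-butene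
Product: 15 (4aR,7aR)-4a,7a-dimethyl-1-(3-methylbut-2-en-1-yl)hexahydrocyclopenta[c]pyran-3(1H)-one (C-1 epimers)
Conditions: second-generation Grubbs catalyst RuCl2(H2IMes)(PCy3)(=CHPh) (3 mol %), 2-methyl-2-butene/CH2Cl2, 40 °C
Reagents that add atoms: none
Why: Olefin cross-metathesis with excess 2-methyl-2-butene converts the allyl group into the prenyl group; the lactone is inert.

Step 8
Reactants: 15 (4aR,7aR)-4a,7a-dimethyl-1-(3-methylbut-2-en-1-yl)hexahydrocyclopenta[c]pyran-3(1H)-one
Product: 16 (4aR,7aR)-1-{[(2S)-3,3-dimethyloxiran-2-yl]methyl}-4a,7a-dimethylhexahydrocyclopenta[c]pyran-3(1H)-one (C-1 epimers)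
Conditions: ent-Shi ketone (L-fructose-derived, 30 mol %), KHSO5 (as 2KHSO5·KHSO4·K2SO4), K2CO3, n-Bu4NHSO4, MeCN/dimethoxymethane/aq. Na2B4O7 buffer, −5 to 0 °C
Reagents that add atoms: potassium peroxymonosulfate, [K+].[O-]S(=O)(=O)OO
Why: Shi asymmetric epoxidation; the chiral dioxirane attacks the trisubstituted alkene through a spiro transition state under reagent control, and the L-series ketone gives the (S)-oxirane.

Step 9
Reactants: 16 (4aR,7aR)-1-{[(2S)-3,3-dimethyloxiran-2-yl]methyl}-4a,7a-dimethylhexahydrocyclopenta[c]pyran-3(1H)-one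
Product: 17 (4aR,7aR)-1-{[(2S)-3,3-dimethyloxiran-2-yl]methyl}-4a,7a-dimethyloctahydrocyclopenta[c]pyran-3-ol (lactol; C-1 and C-3 epimers)
Conditions: i-Bu2AlH (1.2 equiv), CH2Cl2, −78 °C; aq. potassium sodium tartrate (KNaC4H4O6)
Reagents that add atoms: none
Why: Half-reduction of the lactone stops at the aluminium hemiacetal at −78 °C; the hindered trisubstituted epoxide is not touched.

Step 10
Reactants: 18 o-cresol
Product: 19 2-hydroxy-3-methylbenzaldehyde
Conditions: (CH2O)n, MgCl2, Et3N, MeCN, reflux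
Reagents that add atoms: paraformaldehyde (formaldehyde), C=O
Why: Casnati–Skattebøl ortho-formylation; the magnesium phenoxide delivers formaldehyde to the only free ortho position and a second formaldehyde accepts hydride.

Step 11
Reactants: 19 2-hydroxy-3-methylbenzaldehyde
Product: 21 2,5-dihydroxy-3-methylbenzaldehyde, via aryl sulfate salt 20 (not isolated)
Conditions: K2S2O8, 10% aq. NaOH, 15 °C, 20 h; then HCl, 90 °C
Reagents that add atoms: potassium peroxodisulfate, [K+].[K+].[O-]S(=O)(=O)OOS(=O)(=O)[O-]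
Why: Elbs persulfate oxidation; the phenoxide is attacked para by peroxodisulfate and the aryl sulfate is hydrolysed (modest yield, early stage, starting material recovered).

Step 12
Reactants: 21 2,5-dihydroxy-3-methylbenzaldehyde
Product: 22 3-methyl-2,5-bis[(triisopropylsilyl)oxy]benzaldehyde
Conditions: i-Pr3SiOTf (2.4 equiv), 2,6-lutidine, CH2Cl2, 0 °C → rt
Reagents that add atoms: triisopropylsilyl trifluoromethanesulfonate, CC(C)[Si](C(C)C)(C(C)C)OS(=O)(=O)C(F)(F)F
Why: Silyl triflate silylation reaches the hindered, hydrogen-bonded phenol; triisopropylsilyl ethers resist organoaluminium, alkoxide and silyl migration and fall to fluoride at the end.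

Step 13
Reactants: 22 3-methyl-2,5-bis[(triisopropylsilyl)oxy]benzaldehyde
Product: 23 {3-methyl-2,5-bis[(triisopropylsilyl)oxy]phenyl}methanol
Conditions: NaBH4, THF/MeOH, 0 °C
Reagents that add atoms: none
Why: Borohydride reduction of the aldehyde; protonation in methanol outpaces any O-to-O silyl shift.

Step 14
Reactants: 23 {3-methyl-2,5-bis[(triisopropylsilyl)oxy]phenyl}methanol
Product: 24 1-(chloromethyl)-3-methyl-2,5-bis[(triisopropylsilyl)oxy]benzene
Conditions: PPh3, N-chlorosuccinimide, THF, 0 °C → rt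
Reagents that add atoms: N-chlorosuccinimide, ClN1C(=O)CCC1=O
Why: Appel-type chlorination through the alkoxyphosphonium salt under neutral conditions that leave the aryl silyl ethers intact.

Step 15
Reactants: 25 propargyl alcohol; 24 1-(chloromethyl)-3-methyl-2,5-bis[(triisopropylsilyl)oxy]benzene
Product: 27 (E)-2-methyl-4-{3-methyl-2,5-bis[(triisopropylsilyl)oxy]phenyl}but-2-en-1-ol, via alkenylalane 26 (not isolated)
Conditions: AlMe3 (3 equiv), Cp2ZrCl2 (25 mol %), ClCH2CH2Cl, 0 °C → rt; then 24, Pd(PPh3)4 (5 mol %), THF, rt; dilute HCl work-up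
Reagents that add atoms: trimethylaluminium, C[Al](C)C
Why: Negishi zirconium-catalysed syn-carboalumination places methyl and aluminium cis on the alkyne, and the palladium-catalysed alkenyl–benzyl cross-coupling proceeds with retention, which fixes the E-trisubstituted alkene.

Step 16
Reactants: 27 (E)-2-methyl-4-{3-methyl-2,5-bis[(triisopropylsilyl)oxy]phenyl}but-2-en-1-ol
Product: 28 tert-butyl (E)-2-methyl-4-{3-methyl-2,5-bis[(triisopropylsilyl)oxy]phenyl}but-2-en-1-yl carbonate
Conditions: Boc2O, DMAP (10 mol %), MeCN, rt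
Reagents that add atoms: di-tert-butyl dicarbonate, CC(C)(C)OC(=O)OC(=O)OC(C)(C)C
Why: Acyl transfer gives an allylic carbonate that zerovalent palladium ionises readily and that releases tert-butoxide as an internal base.

Step 17
Reactants: 17 (4aR,7aR)-1-{[(2S)-3,3-dimethyloxiran-2-yl]methyl}-4a,7a-dimethyloctahydrocyclopenta[c]pyran-3-ol; 28 tert-butyl (E)-2-methyl-4-{3-methyl-2,5-bis[(triisopropylsilyl)oxy]phenyl}but-2-en-1-yl carbonate
Product: 29 (E)-1-[(1R,2R)-2-{2-[(2S)-3,3-dimethyloxiran-2-yl]-1-hydroxyethyl}-1,2-dimethylcyclopentyl]-4-methyl-6-{3-methyl-2,5-bis[(triisopropylsilyl)oxy]phenyl}hex-4-en-2-one (carbinol epimers; in equilibrium with its cyclic hemiketal)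
Conditions: Pd2(dba)3 (2.5 mol %), Xantphos (6 mol %), 3-(2,6-diisopropylphenyl)-4,5-dimethylthiazolium perchlorate (10 mol %), KOtBu (10 mol %), toluene, 50 °C
Reagents that add atoms: none
Why: Proposed new method: carbene/palladium umpolung allylation of a lactol-masked aliphatic aldehyde. Ring–chain tautomerism frees the δ-hydroxy aldehyde, the thiazolylidene turns it into a Breslow intermediate (acyl anion equivalent), and this attacks the unsubstituted CH2 terminus of the syn π-allyl complex formed when zerovalent palladium ionises E-carbonate 28. Collapse of the adduct releases the carbene and the β,γ-unsaturated ketone, and the tert-butoxide set free by decarboxylation regenerates the carbene. The E geometry is kept because C–C bond formation at the remote terminus is expected to outrun syn/anti exchange, and no new stereocentre of the target is made. The closest known reaction type is the cooperative carbene/palladium allylation of aromatic aldehydes with allylic carbonates, which has not been shown for an aliphatic, β-quaternary, lactol-masked aldehyde or for a 2-methyl-substituted allyl unit.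

Step 18
Reactants: 29 (E)-1-[(1R,2R)-2-{2-[(2S)-3,3-dimethyloxiran-2-yl]-1-hydroxyethyl}-1,2-dimethylcyclopentyl]-4-methyl-6-{3-methyl-2,5-bis[(triisopropylsilyl)oxy]phenyl}hex-4-en-2-one
Product: 30 (E)-1-[(1R,2R)-2-{[(2S)-3,3-dimethyloxiran-2-yl]acetyl}-1,2-dimethylcyclopentyl]-4-methyl-6-{3-methyl-2,5-bis[(triisopropylsilyl)oxy]phenyl}hex-4-en-2-one
Conditions: Dess–Martin periodinane (1.5 equiv), pyridine (5 equiv), CH2Cl2, 0 °C → rt
Reagents that add atoms: none
Why: Dess–Martin oxidation of the open hydroxy-ketone tautomer gives the second ketone under buffered, non-basic conditions that spare the β,γ-epoxy ketone and the β,γ-alkene, and removes the carbinol epimers.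

Step 19
Reactants: 30 (E)-1-[(1R,2R)-2-{[(2S)-3,3-dimethyloxiran-2-yl]acetyl}-1,2-dimethylcyclopentyl]-4-methyl-6-{3-methyl-2,5-bis[(triisopropylsilyl)oxy]phenyl}hex-4-en-2-one
Product: 31 (E)-6-(2,5-dihydroxy-3-methylphenyl)-1-[(1R,2R)-2-{[(2S)-3,3-dimethyloxiran-2-yl]acetyl}-1,2-dimethylcyclopentyl]-4-methylhex-4-en-2-one (CNP0357486.2)
Conditions: n-Bu4NF (2.2 equiv), AcOH (2.4 equiv), THF, 0 °C, argon
Reagents that add atoms: none
Why: Fluoride cleavage of the aryl silyl ethers, buffered with acetic acid so that no free phenoxide or alkoxide can trigger epoxide β-elimination, aldol closure of the 1,5-diketone or alkene conjugation.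

**Compound list**

1 | 1,2-dimethylcyclopentene | CC1=C(C)CCC1 | starting material
2 | trichloroacetyl chloride | ClC(=O)C(Cl)(Cl)Cl | starting material
3 | dichloroketene | O=C=C(Cl)Cl | intermediate (not isolated)
4 | cis-7,7-dichloro-1,5-dimethylbicyclo[3.2.0]heptan-6-one (racemate; one enantiomer drawn) | O=C1[C@@]2(C)CCC[C@@]2(C)C1(Cl)Cl | intermediate
5 | cis-2,2-dichloro-1,5-dimethylbicyclo[3.3.0]octan-3-one (racemate; one enantiomer drawn) | O=C1C[C@@]2(C)CCC[C@@]2(C)C1(Cl)Cl | intermediate
6 | cis-1,5-dimethylbicyclo[3.3.0]octan-3-one (meso) | O=C1C[C@@]2(C)CCC[C@@]2(C)C1 | intermediate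
7 | lithium (3aS,6aR)-3a,6a-dimethyl-1,3a,4,5,6,6a-hexahydropentalen-2-olate | [Li]OC1=C[C@]2(C)CCC[C@]2(C)C1 | intermediate (not isolated)
8 | trimethyl{[(3aS,6aR)-3a,6a-dimethyl-1,3a,4,5,6,6a-hexahydropentalen-2-yl]oxy}silane | C[Si](C)(C)OC1=C[C@]2(C)CCC[C@]2(C)C1 | intermediate
9 | trimethylsilyl 2-[(1R,2R)-2-formyl-1,2-dimethylcyclopentyl]acetate | C[Si](C)(C)OC(=O)C[C@@]1(C)CCC[C@@]1(C)C=O | intermediate (not isolated)
10 | 2-[(1R,2R)-2-formyl-1,2-dimethylcyclopentyl]acetic acid | OC(=O)C[C@@]1(C)CCC[C@@]1(C)C=O | intermediate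
11 | allylmagnesium bromide | C=CC[Mg]Br | starting material
12 | 2-[(1R,2R)-2-(1-hydroxybut-3-en-1-yl)-1,2-dimethylcyclopentyl]acetic acid (carbinol epimers) | OC(=O)C[C@@]1(C)CCC[C@@]1(C)C(O)CC=C | intermediate (not isolated)
13 | (4aR,7aR)-4a,7a-dimethyl-1-(prop-2-en-1-yl)hexahydrocyclopenta[c]pyran-3(1H)-one (C-1 epimers) | O=C1C[C@@]2(C)CCC[C@@]2(C)C(CC=C)O1 | intermediate
14 | 2-methyl-2-butene | CC=C(C)C | starting material
15 | (4aR,7aR)-4a,7a-dimethyl-1-(3-methylbut-2-en-1-yl)hexahydrocyclopenta[c]pyran-3(1H)-one (C-1 epimers) | O=C1C[C@@]2(C)CCC[C@@]2(C)C(CC=C(C)C)O1 | intermediate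
16 | (4aR,7aR)-1-{[(2S)-3,3-dimethyloxiran-2-yl]methyl}-4a,7a-dimethylhexahydrocyclopenta[c]pyran-3(1H)-one (C-1 epimers) | O=C1C[C@@]2(C)CCC[C@@]2(C)C(C[C@@H]3OC3(C)C)O1 | intermediate
17 | (4aR,7aR)-1-{[(2S)-3,3-dimethyloxiran-2-yl]methyl}-4a,7a-dimethyloctahydrocyclopenta[c]pyran-3-ol (C-1 and C-3 epimers) | OC1C[C@@]2(C)CCC[C@@]2(C)C(C[C@@H]3OC3(C)C)O1 | intermediate
18 | o-cresol | Cc1ccccc1O | starting material
19 | 2-hydroxy-3-methylbenzaldehyde | Cc1cccc(C=O)c1O | intermediate
20 | potassium 3-formyl-4-hydroxy-5-methylphenyl sulfate | Cc1cc(OS(=O)(=O)[O-])cc(C=O)c1O.[K+] | intermediate (not isolated)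
21 | 2,5-dihydroxy-3-methylbenzaldehyde | Cc1cc(O)cc(C=O)c1O | intermediate
22 | 3-methyl-2,5-bis[(triisopropylsilyl)oxy]benzaldehyde | Cc1cc(O[Si](C(C)C)(C(C)C)C(C)C)cc(C=O)c1O[Si](C(C)C)(C(C)C)C(C)C | intermediate
23 | {3-methyl-2,5-bis[(triisopropylsilyl)oxy]phenyl}methanol | Cc1cc(O[Si](C(C)C)(C(C)C)C(C)C)cc(CO)c1O[Si](C(C)C)(C(C)C)C(C)C | intermediate
24 | 1-(chloromethyl)-3-methyl-2,5-bis[(triisopropylsilyl)oxy]benzene | Cc1cc(O[Si](C(C)C)(C(C)C)C(C)C)cc(CCl)c1O[Si](C(C)C)(C(C)C)C(C)C | intermediate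
25 | propargyl alcohol | C#CCO | starting material
26 | dimethyl{(E)-3-[(dimethylalumanyl)oxy]-2-methylprop-1-en-1-yl}alumane | C[Al](C)OC/C(C)=C/[Al](C)C | intermediate (not isolated)
27 | (E)-2-methyl-4-{3-methyl-2,5-bis[(triisopropylsilyl)oxy]phenyl}but-2-en-1-ol | C/C(=C\Cc1cc(O[Si](C(C)C)(C(C)C)C(C)C)cc(C)c1O[Si](C(C)C)(C(C)C)C(C)C)CO | intermediate
28 | tert-butyl (E)-2-methyl-4-{3-methyl-2,5-bis[(triisopropylsilyl)oxy]phenyl}but-2-en-1-yl carbonate | C/C(=C\Cc1cc(O[Si](C(C)C)(C(C)C)C(C)C)cc(C)c1O[Si](C(C)C)(C(C)C)C(C)C)COC(=O)OC(C)(C)C | intermediate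
29 | (E)-1-[(1R,2R)-2-{2-[(2S)-3,3-dimethyloxiran-2-yl]-1-hydroxyethyl}-1,2-dimethylcyclopentyl]-4-methyl-6-{3-methyl-2,5-bis[(triisopropylsilyl)oxy]phenyl}hex-4-en-2-one (carbinol epimers) | C/C(=C\Cc1cc(O[Si](C(C)C)(C(C)C)C(C)C)cc(C)c1O[Si](C(C)C)(C(C)C)C(C)C)CC(=O)C[C@@]1(C)CCC[C@@]1(C)C(O)C[C@@H]1OC1(C)C | intermediate
30 | (E)-1-[(1R,2R)-2-{[(2S)-3,3-dimethyloxiran-2-yl]acetyl}-1,2-dimethylcyclopentyl]-4-methyl-6-{3-methyl-2,5-bis[(triisopropylsilyl)oxy]phenyl}hex-4-en-2-one | C/C(=C\Cc1cc(O[Si](C(C)C)(C(C)C)C(C)C)cc(C)c1O[Si](C(C)C)(C(C)C)C(C)C)CC(=O)C[C@@]1(C)CCC[C@@]1(C)C(=O)C[C@@H]1OC1(C)C | intermediate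
31 | (E)-6-(2,5-dihydroxy-3-methylphenyl)-1-[(1R,2R)-2-{[(2S)-3,3-dimethyloxiran-2-yl]acetyl}-1,2-dimethylcyclopentyl]-4-methylhex-4-en-2-one | C/C(=C\Cc1cc(O)cc(C)c1O)CC(=O)C[C@@]1(C)CCC[C@@]1(C)C(=O)C[C@@H]1OC1(C)C | target

**Step count**

Total: 19 steps. Longest linear sequence: 12 steps (steps 1–9, then 17–19); the aryl–alkene branch (steps 10–16) joins at step 17.

**Steps most likely to fail, with fallbacks**

Step 4 (asymmetric deprotonation). The α-CH2 groups are flanked by quaternary carbons, so rate and enantioselectivity of the chiral-base deprotonation are uncertain. The fallback sets out from 6 and returns at 13, replacing asymmetric deprotonation by a resolution through diastereomers. Ketone 6 is deprotonated with lithium diisopropylamide and silylated to the racemic trimethylsilyl enol ether F1, which is ozonised as in step 5 through the racemic trimethylsilyl ester F2 to the racemic aldehyde acid F3. Me3SiCHN2 gives the racemic methyl ester F4. Reagent-controlled Brown allylation with one enantiomer of B-allyldiisopinocampheylborane (Et2O, −78 °C; NaBO3 work-up) gives the hydroxy esters F5, in which the carbinol configuration is the same for both ring enantiomers. Lactonisation (TsOH) turns them into two diastereomeric lactones that are separated on silica: the unwanted (4aS,7aS)-lactone F6 is discarded, and the (4aR,7aR)-lactone (assigned by X-ray or correlation) is compound 13 as a single C-1 epimer.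

Step 17 (the proposed carbene/palladium union). Likely failure modes are O-allylation of the lactol, slow carbene addition to the masked aldehyde, partial E/Z erosion through syn/anti exchange, and base-induced conjugation of the product. The fallback uses known chemistry, sets out from 17 and 27, and returns at 30. Alcohol 27 is converted with N-chlorosuccinimide/Me2S (CH2Cl2, −20 °C) into the allylic chloride F7. Reactive barium (from BaI2 and lithium biphenylide, THF, −78 °C) turns F7 into the allylbarium chloride F8, which adds to lactol 17 (2.2 equiv of F8, −78 °C) at its unsubstituted α-carbon with retention of the E geometry to give the diol F9. Dess–Martin oxidation of both carbinols under the conditions of step 18 (3 equiv) gives diketone 30.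

Step 19 (final desilylation). The product carries a β,γ-epoxy ketone, a 1,5-diketone, a β,γ-unsaturated ketone and an air-sensitive hydroquinone, so even buffered fluoride may cause elimination, aldol closure or oxidation. The fallback sets out from 29 and returns at 31, moving the desilylation ahead of the oxidation and ending with a neutral reduction. Hydroxy ketone 29 is desilylated with n-Bu4NF/AcOH (THF, 0 °C) to the hydroquinone alcohol F10. Dess–Martin periodinane (3.5 equiv, pyridine, CH2Cl2) oxidises both the carbinol and the hydroquinone to the quinone diketone F11. Brief shaking with aqueous Na2S2O4 in EtOAc under argon reduces only the quinone and gives target 31.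

**Further compounds**

F1 | step 4 | racemic trimethyl[(3a,6a-dimethyl-1,3a,4,5,6,6a-hexahydropentalen-2-yl)oxy]silane (cis; one enantiomer drawn) | C[Si](C)(C)OC1=C[C@]2(C)CCC[C@]2(C)C1
F2 | step 4 | racemic trimethylsilyl 2-[(1R*,2R*)-2-formyl-1,2-dimethylcyclopentyl]acetate (not isolated; one enantiomer drawn) | C[Si](C)(C)OC(=O)C[C@@]1(C)CCC[C@@]1(C)C=O
F3 | step 4 | racemic 2-[(1R*,2R*)-2-formyl-1,2-dimethylcyclopentyl]acetic acid (one enantiomer drawn) | OC(=O)C[C@@]1(C)CCC[C@@]1(C)C=O
F4 | step 4 | racemic methyl 2-[(1R*,2R*)-2-formyl-1,2-dimethylcyclopentyl]acetate (one enantiomer drawn) | COC(=O)C[C@@]1(C)CCC[C@@]1(C)C=O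
F5 | step 4 | methyl 2-[2-(1-hydroxybut-3-en-1-yl)-1,2-dimethylcyclopentyl]acetate (both ring enantiomers with one reagent-set carbinol configuration; (1R,2R) component drawn) | COC(=O)C[C@@]1(C)CCC[C@@]1(C)C(O)CC=C
F6 | step 4 | (4aS,7aS)-4a,7a-dimethyl-1-(prop-2-en-1-yl)hexahydrocyclopenta[c]pyran-3(1H)-one (unwanted diastereomer) | O=C1C[C@]2(C)CCC[C@]2(C)C(CC=C)O1
F7 | step 17 | 1-[(E)-4-chloro-3-methylbut-2-en-1-yl]-3-methyl-2,5-bis[(triisopropylsilyl)oxy]benzene | C/C(=C\Cc1cc(O[Si](C(C)C)(C(C)C)C(C)C)cc(C)c1O[Si](C(C)C)(C(C)C)C(C)C)CCl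
F8 | step 17 | [(E)-2-methyl-4-{3-methyl-2,5-bis[(triisopropylsilyl)oxy]phenyl}but-2-en-1-yl]barium chloride | C/C(=C\Cc1cc(O[Si](C(C)C)(C(C)C)C(C)C)cc(C)c1O[Si](C(C)C)(C(C)C)C(C)C)C[Ba]Cl
F9 | step 17 | (E)-1-[(1R,2R)-2-{2-[(2S)-3,3-dimethyloxiran-2-yl]-1-hydroxyethyl}-1,2-dimethylcyclopentyl]-4-methyl-6-{3-methyl-2,5-bis[(triisopropylsilyl)oxy]phenyl}hex-4-en-2-ol (carbinol epimers) | C/C(=C\Cc1cc(O[Si](C(C)C)(C(C)C)C(C)C)cc(C)c1O[Si](C(C)C)(C(C)C)C(C)C)CC(O)C[C@@]1(C)CCC[C@@]1(C)C(O)C[C@@H]1OC1(C)C
F10 | step 19 | (E)-6-(2,5-dihydroxy-3-methylphenyl)-1-[(1R,2R)-2-{2-[(2S)-3,3-dimethyloxiran-2-yl]-1-hydroxyethyl}-1,2-dimethylcyclopentyl]-4-methylhex-4-en-2-one (carbinol epimers) | C/C(=C\Cc1cc(O)cc(C)c1O)CC(=O)C[C@@]1(C)CCC[C@@]1(C)C(O)C[C@@H]1OC1(C)C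
F11 | step 19 | 2-[(E)-6-[(1R,2R)-2-{[(2S)-3,3-dimethyloxiran-2-yl]acetyl}-1,2-dimethylcyclopentyl]-3-methyl-5-oxohex-2-en-1-yl]-6-methylcyclohexa-2,5-diene-1,4-dione | C/C(=C\CC1=CC(=O)C=C(C)C1=O)CC(=O)C[C@@]1(C)CCC[C@@]1(C)C(=O)C[C@@H]1OC1(C)C
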